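The decision is the order in which E and Q meet.

    Q + L → Z + D (k1 = 0.00263 /M/s)
    E + Q → L + D (k2 = 0.0746 /M/s)
    2 E → E2 (k3 = 0.0947 /M/s)

| setting | west | south | north-west | east |
|---|---|---|---|---|
| E | 0.20 M | 0.20 M (fed, over 4.00 min) | 0.20 M | 0.20 M |
| Q | 1.50 equiv | 1.50 equiv | 1.50 equiv | 1.50 equiv (fed, over 4.00 min) |
| remark | one stirred flow tank at steady state, fed with the mixture as stated, mean residence time 5.0 min | a stirred flask in which E is dosed at a steady rate over 4.00 min without added volume, worked up at 5.0 min | a closed flask charged with all of it at once and left for 5.0 min | all but Q at the start; Q goes in evenly over 4.00 min, the run ends at 5.0 min |
| time |  | 5.0 min | 5.0 min | 5.0 min |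

- the set-up with the highest amount of L at the outlet or at the end, in percent of the E put in ("none" if the first two lie within 2 percentage points) (west / south / north-west / east / none)
- amount of L at the outlet or at the end, in percent of the E put in, west
- amount of L at the outlet or at the end, in percent of the E put in, south
- amount of L at the outlet or at the end, in percent of the E put in, north-west
- amount of L at the outlet or at the end, in percent of the E put in, east

- percentages count the E that a species holds: one E2 counts as two
- a step written with two of one species runs at k times the square of its concentration and takes two of it each time
- the stated concentrations are those of everything mixed, before any reaction; amounts are the same in each set-up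
- the feed brings no volume worth counting
- run time (south): 5.0 min

The over-addition of Q to L is set aside in this reckoning: in north-west, with [Q] as charged, L has a half-life of 15 min by that path, longer than the run of 5.0 min. So the question becomes how E divides. With 0.300 M of Q, call the split ratio of the charged mixture, the rate of E use by dimerisation over that by addition to Q (a selectivity factor), 1.69; the ratio moves with [E]/[Q].

At a ratio of 1 both paths take E equally, and north-west starts above that. Summing the addition's share as [E] falls, with [Q] held as charged, gives a ceiling for north-west, since [Q] can only fall: 58.5 %.

But south holds [E] down. At [Q] as charged, the lifetime of E by addition is 0.745 min, shorter than the dose, so [E] sits near 0.0372 M and the ratio near 0.315, below the charged value. At that ratio, with [Q] as charged, addition takes 76.0 % of the E in south, an estimate for the steady stretch of the dose and not a bound.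

East is the reverse. In east, E by dimerisation alone has a first half-life of 0.440 min, shorter than the dose, and at that moment, counting the Q fed so far as unreacted, the ratio is near 7.69, above the charged value. This reckoning ranks south over north-west over east and does not place west.

The forecast named south, with 51 % for west, 61 % for south, 48.5 % for north-west and 21 % for east, holding that “whatever keeps E low while Q stays high favours L”.

The simulation gives 51.3 % for west, 63.5 % for south, 48.0 % for north-west and 20.7 % for east, so south comes first.

In east the split ratio read 16 at 0.277 min, above the charged value, and at 2.50 min E2 held 76.0 % of the E. In south at 2.50 min, with E at 16.8 % of the E charged and Q at 75.0 % of its own charge, the same ratio comes to 0.379, below the even split, and at 5.00 min E2 held 24.2 %.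

The numbers of this flask stand for no real mixture.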